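**Retrosynthetic overview**
- The target comes from an 8,17-epoxide, which comes from an 8-oxo-17-nor keto ester. C17 is added last by methylene transfer, and radical epoxide isomerisation then places the C7=C8 bond.
- The 8-ketone (six-membered ring B) comes from an oxidative 1,2-shift ring expansion of a (Z)-alkylidene hydrindene. C10 moves from C8 to C9, which makes the C9–C10 bond and turns the five-membered ring into ring B.
- The alkylidene hydrindene comes from a Wittig union of (R)-Hajos–Parrish ketone with a C9–C15 ylide. Ring A is finished by deconjugative gem-dimethylation and hydride reduction.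
- The Hajos–Parrish ketone comes from 2-methylcyclopentane-1,3-dione and methyl vinyl ketone (D-proline fixes C10). The ylide comes from (R)-β-butyrolactone and 3-chloropropan-1-ol (C13 is set by SN2 inversion).
- Ring order: the five-membered precursor of ring B is bought, ring A is annulated onto it, and ring B is made by the 5→6 expansion. C5 is set afterwards by HAT hydrogenation and C9 by equilibration.

Assumption: labdane numbering (C10 = angular carbon, C20 = its methyl) is used for all bicyclic compounds, and D-proline and (R)-β-butyrolactone are taken as purchasable in at least 98% ee.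

**Step 1**
Reactants: 1 2-methylcyclopentane-1,3-dione; 2 but-3-en-2-one (methyl vinyl ketone)
Product: 3 2-methyl-2-(3-oxobutyl)cyclopentane-1,3-dione
Conditions: H2O, AcOH (cat.), 70 °C
Reagents that add atoms: none
Why: Michael addition of the acidic 1,3-dione to the enone builds the still prochiral quaternary C10 and brings in C1–C4 of ring A.

**Step 2**
Reactants: 3 2-methyl-2-(3-oxobutyl)cyclopentane-1,3-dione
Product: 5 (7aR)-7a-methyl-2,3,7,7a-tetrahydro-1H-indene-1,5(6H)-dione ((R)-Hajos–Parrish ketone), via ketol 4 (not isolated)
Conditions: D-proline (3 mol %), DMF, 16 °C; then H2SO4 (cat.), 95 °C; recrystallise from Et2O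
Reagents that add atoms: none
Why: In this Hajos–Parrish–Eder–Sauer–Wiechert enamine aldol, D-proline differentiates the two enantiotopic ring ketones and so fixes C10 (mirror image of the L-proline product), and acid dehydration of the cis-ketol closes ring A as the enone.

**Step 3**
Reactants: 6 3-chloropropan-1-ol; 7 (R)-4-methyloxetan-2-one ((R)-β-butyrolactone)
Product: 9 (R)-6-hydroxy-3-methylhexanoic acid, via Grignard alkoxide 8 (not isolated)
Conditions: 6, MeMgCl, THF, −20 °C; Mg, reflux; then CuBr·SMe2 (10 mol %), 7, THF–Me2S, −30 → 0 °C; aq. HCl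
Reagents that add atoms: none
Why: Copper-catalysed SN2 alkyl–oxygen opening of the β-lactone by the Normant-type Grignard reagent proceeds with clean inversion at the methyl-bearing carbon, which carries the lactone stereocentre into C13 (R) and delivers the free acid directly.

**Step 4**
Reactants: 9 (R)-6-hydroxy-3-methylhexanoic acid
Product: 11 [(4R)-5-carboxy-4-methylpentyl]triphenylphosphonium bromide, via bromo acid 10 (not isolated)
Conditions: 48% aq. HBr, reflux; evaporate; PPh3, MeCN, reflux
Reagents that add atoms: hydrogen bromide, Br; triphenylphosphine, c1ccc(cc1)P(c1ccccc1)c1ccccc1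
Why: SN2 bromination of the primary alcohol followed by SN2 quaternisation of PPh3 is the standard preparation of ω-carboxyalkyl phosphonium salts and does not touch C13.

**Step 5**
Reactants: 5 (R)-Hajos–Parrish ketone; 11 phosphonium bromide
Product: 13 (13R)-enone acid in which the C8 ketone of 5 is replaced by the (Z)-5-carboxy-4-methylpentylidene group (chain cis to C10), via ylide 12 (not isolated)
Conditions: 11 (2.2 equiv), KN(SiMe3)2 (4.4 equiv), THF, 0 °C; add 5, −40 → 45 °C; aq. HCl
Reagents that add atoms: none
Why: In this Wittig olefination the carboxylate form of the ylide cannot acylate itself, the saturated cyclopentanone is more electrophilic than the enone (which excess basic ylide also masks as its dienolate), and the unstabilised ylide gives the Z alkene as with 17-keto steroids, a geometry that has no consequence later.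

**Step 6**
Reactants: 13 (Z)-alkylidene enone acid
Product: 14 methyl ester of the 4,4-dimethyl-3-oxo-5(6)-ene (Z)-alkylidene hydrindene
Conditions: KOtBu (3.1 equiv), tBuOH–THF, 0 °C; MeI (6 equiv), 0 → 23 °C
Reagents that add atoms: iodomethane, CI
Why: Classical deconjugative α,α-dimethylation through the extended thermodynamic dienolate (formed twice) installs C18 and C19 and moves the alkene to C5=C6, the third equivalent of MeI esterifies the carboxylate once the base is used up, and no stereocentre is formed.

**Step 7**
Reactants: 14 4,4-dimethyl-3-ketone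
Product: 15 3-hydroxy (Z)-alkylidene hydrindene methyl ester (3-OH equatorial and cis to C20)
Conditions: NaBH4, MeOH, 0 °C
Reagents that add atoms: none
Why: Hydride reduction of the hindered ketone takes place from the face opposite C20 and the axial C4 methyl, as in 4,4-dimethyl-5-en-3-one steroids, which sets C3 with the equatorial hydroxyl while the ester and both alkenes survive.

**Step 8**
Reactants: 15 3-hydroxy (Z)-alkylidene hydrindene methyl ester
Product: 17 methyl (13R)-3-hydroxy-8-oxo-17-nor-ent-labd-5-en-15-oate (C9 epimer mixture), via methoxy iodane 16 (not isolated)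
Conditions: PhI(OH)OTs (1.1 equiv), MeOH–H2O 95:5, CH2Cl2, −20 → 20 °C; aq. NaHCO3
Reagents that add atoms: [hydroxy(tosyloxy)iodo]benzene (Koser's reagent, net source of the ketone oxygen), Cc1ccc(cc1)S(=O)(=O)OI(O)c1ccccc1
Why: Proposed new method: oxidative semipinacol-type ring expansion of a purely aliphatic trisubstituted alkylidenecyclopentane by trivalent iodine, in which PhI(OH)+ adds at C9 of the exposed exocyclic C8=C9 bond (C5=C6 is buried between C4 and C10), methanol caps the tertiary C8, and loss of the hypernucleofuge PhI from C9 is coupled to the antiperiplanar 1,2-shift of the best migrating group, the fully substituted allylic C10 (retention at C10; C7 is only a CH2), so that the C9–C10 bond and six-membered ring B form together and the C8 methoxycarbenium ion is hydrolysed to the ketone, driven by C=O formation and relief of cyclopentane strain; the closest known reaction types are the Koser-reagent ring expansion of 1-alkylidene benzocycloalkanes (aryl shift only) and the Tl(NO3)3 ring enlargement of simple methylenecycloalkanes; C9 arises as an epimer mixture and is corrected in step 9.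

**Step 9**
Reactants: 17 Δ5-8-keto ester
Product: 19 methyl (13R)-3-hydroxy-8-oxo-17-nor-ent-labdan-15-oate (H5 trans to C20; C9 side chain equatorial and cis to C20), via epimer mixture 18 (not isolated)
Conditions: Mn(dpm)3 (10 mol %), PhSiH3, tBuOOH, iPrOH, 22 °C; then K2CO3, MeOH, 23 °C
Reagents that add atoms: none
Why: In this Mn–H hydrogen-atom-transfer hydrogenation H• adds to C6, the tertiary C5 radical takes its second hydrogen from the face opposite the two axial methyls (C20 and one C4 methyl) to give the favoured trans-decalin, and carbonate then equilibrates the enolisable C9 to the more stable equatorial side chain.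

**Step 10**
Reactants: 19 trans-decalone keto ester
Product: 20 8,17-epoxide (spiro-oxirane at C8 with oxygen axial and cis to C20)
Conditions: Me3SI (3 equiv), KN(SiMe3)2 (3 equiv), THF, 0 °C; add 19, 0 → 23 °C
Reagents that add atoms: trimethylsulfonium iodide, C[S+](C)C.[I-]
Why: Corey–Chaykovsky methylene transfer brings in C17, the ylide approaches the C8 ketone equatorially to avoid the syn-axial C20 (CH2 equatorial, O axial), the ester and the 3-alkoxide are inert, and the new C8 centre is erased in step 11.

**Step 11**
Reactants: 20 8,17-epoxide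
Product: 21 methyl (3R,5S,9S,10S,13R)-3,17-dihydroxylabd-7-en-15-oate (CNP0313905.1)
Conditions: Cp2TiCl2 (2.5 equiv), Mn powder, THF, 23 °C; then 1 M HCl
Reagents that add atoms: none
Why: In this radical epoxide-to-allylic-alcohol isomerisation, trivalent titanium (Cp2TiCl) opens the oxirane homolytically to the tertiary C8 radical with oxygen kept on C17, and a second Cp2TiCl removes the most accessible β-hydrogen (C7–H rather than the shielded tertiary C9–H), which gives the C7=C8 bond and leaves all stereocentres untouched.

**Compound list**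
1 | 2-methylcyclopentane-1,3-dione | CC1C(=O)CCC1=O | starting material
2 | but-3-en-2-one | CC(=O)C=C | starting material
3 | 2-methyl-2-(3-oxobutyl)cyclopentane-1,3-dione | CC(=O)CCC1(C)C(=O)CCC1=O | intermediate
4 | (3aR,7aR)-3a-hydroxy-7a-methylhexahydro-1H-indene-1,5-dione (cis-ketol) | C[C@@]12CCC(=O)C[C@]1(O)CCC2=O | intermediate
5 | (7aR)-7a-methyl-2,3,7,7a-tetrahydro-1H-indene-1,5(6H)-dione | C[C@@]12CCC(=O)C=C1CCC2=O | intermediate
6 | 3-chloropropan-1-ol | OCCCCl | starting material
7 | (R)-4-methyloxetan-2-one | C[C@@H]1CC(=O)O1 | starting material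
8 | ClMg(CH2)3OMgCl (Normant-type reagent) | Cl[Mg]CCCO[Mg]Cl | intermediate
9 | (R)-6-hydroxy-3-methylhexanoic acid | OC(=O)C[C@H](C)CCCO | intermediate
10 | (R)-6-bromo-3-methylhexanoic acid | OC(=O)C[C@H](C)CCCBr | intermediate
11 | [(4R)-5-carboxy-4-methylpentyl]triphenylphosphonium bromide | OC(=O)C[C@H](C)CCC[P+](c1ccccc1)(c1ccccc1)c1ccccc1.[Br-] | intermediate
12 | potassium (R)-3-methyl-6-(triphenylphosphoranylidene)hexanoate | [K+].[O-]C(=O)C[C@H](C)CCC=P(c1ccccc1)(c1ccccc1)c1ccccc1 | intermediate
13 | (13R,8Z)-alkylidene enone acid | C[C@@]12CCC(=O)C=C1CC/C2=C/CC[C@@H](C)CC(=O)O | intermediate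
14 | (13R,8Z)-4,4-dimethyl-3-oxo-5(6)-ene methyl ester | C[C@@]12CCC(=O)C(C)(C)C1=CC/C2=C/CC[C@@H](C)CC(=O)OC | intermediate
15 | (13R,8Z)-3-hydroxy-4,4-dimethyl-5(6)-ene methyl ester (3-OH cis to C20) | C[C@@]12CC[C@@H](O)C(C)(C)C1=CC/C2=C/CC[C@@H](C)CC(=O)OC | intermediate
16 | 8-methoxy-9-(phenyl-λ3-iodanyl) adduct, tosylate (anti adduct, iodine on the face opposite C20) | COC(=O)C[C@H](C)CC[C@@H]([I+]c3ccccc3)[C@@]1(OC)CC=C2C(C)(C)[C@H](O)CC[C@@]12C.Cc1ccc(cc1)S(=O)(=O)[O-] | intermediate
17 | methyl (13R)-3-hydroxy-8-oxo-17-nor-ent-labd-5-en-15-oate, C9 epimer mixture | COC(=O)C[C@H](C)CCC1C(=O)CC=C2C(C)(C)[C@H](O)CC[C@@]12C | intermediate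
18 | methyl (13R)-3-hydroxy-8-oxo-17-nor-ent-labdan-15-oate, C9 epimer mixture | COC(=O)C[C@H](C)CCC1C(=O)CC[C@@H]2C(C)(C)[C@H](O)CC[C@@]12C | intermediate
19 | the same keto ester as the single 9-equatorial epimer | COC(=O)C[C@H](C)CC[C@@H]1C(=O)CC[C@@H]2C(C)(C)[C@H](O)CC[C@@]12C | intermediate
20 | 8,17-epoxide (O axial, cis to C20) | COC(=O)C[C@H](C)CC[C@@H]1[C@@]3(CO3)CC[C@@H]2C(C)(C)[C@H](O)CC[C@@]12C | intermediate
21 | methyl (3R,5S,9S,10S,13R)-3,17-dihydroxylabd-7-en-15-oate | COC(=O)C[C@H](C)CC[C@@H]1C(CO)=CC[C@@H]2C(C)(C)[C@H](O)CC[C@@]12C | target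

**Step count**
- Total steps: 11.
- Longest linear sequence: 9 (steps 1, 2, 5–11). The branch 3, 4, 5–11 is equally long.

**Steps most likely to fail**

*Step 8 (the new ring expansion).* Four side reactions are possible:
- simple 1,2-dimethoxylation or methoxy participation leading to the C9 ketone;
- shift of C7 instead of C10;
- a C20 methyl shift to a C8 cation;
- attack at C5=C6.

The fallback uses known chemistry. It sets out from 15 and comes back at 17. NBS in aqueous acetone at 0 °C adds HOBr to the exocyclic alkene and gives the 8-hydroxy-9-bromide bromohydrin F3. AgBF4 with 2,6-di-tert-butylpyridine in CH2Cl2 then triggers the classical silver-assisted semipinacol ring enlargement of a 1-(1-haloalkyl)cycloalkanol.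

*Step 5 (Wittig on the enedione).* The neopentyl cyclopentanone may be too slow. The enone may then be olefinated, or the dione may be degraded by base. The fallback sets out from 5 and comes back at 13. Ethane-1,2-dithiol with TsOH in AcOH thioketalises only the enone carbonyl and gives the enone dithiolane F1. Wittig reaction of F1 with ylide 12 gives the alkylidene dithiolane acid F2. MeI and CaCO3 in aqueous MeCN at 50 °C then release the enone.

*Step 11 (regiochemistry of the epoxide isomerisation).* Loss of the C9 hydrogen (C8=C9 alkene), deoxygenation to the 8(17)-alkene, or aldehyde formation may compete. The fallback fixes the alkene position by kinetic enolisation instead. It sets out from 19 and comes back at 21.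
- tBuMe2SiOSO2CF3 with 2,6-lutidine gives the 3-silyl ether ketone F4.
- KN(SiMe3)2 and N-(5-chloropyridin-2-yl)bis(trifluoromethanesulfonimide) in THF at −78 °C give the C7=C8 enol triflate F5.
- Stille coupling with Bu3SnCH2OH, Pd(PPh3)4 (zerovalent palladium) and LiCl in dioxane at 95 °C gives the silylated allylic alcohol F6.
- Bu4NF in THF removes the silyl group.

**Further compounds**
F1 | step 5 | (R)-Hajos–Parrish ketone 5-(1,3-dithiolane) | C[C@@]12CCC3(SCCS3)C=C1CCC2=O
F2 | step 5 | (13R,8Z)-alkylidene dithiolane acid | C[C@@]12CCC3(SCCS3)C=C1CC/C2=C/CC[C@@H](C)CC(=O)O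
F3 | step 8 | 8-hydroxy-9-bromide (anti bromohydrin, Br on the face opposite C20) | COC(=O)C[C@H](C)CC[C@@H](Br)[C@@]1(O)CC=C2C(C)(C)[C@H](O)CC[C@@]12C
F4 | step 11 | 3-O-tert-butyldimethylsilyl ether of 19 | COC(=O)C[C@H](C)CC[C@@H]1C(=O)CC[C@@H]2C(C)(C)[C@H](O[Si](C)(C)C(C)(C)C)CC[C@@]12C
F5 | step 11 | C7=C8 enol triflate of F4 | COC(=O)C[C@H](C)CC[C@@H]1C(OS(=O)(=O)C(F)(F)F)=CC[C@@H]2C(C)(C)[C@H](O[Si](C)(C)C(C)(C)C)CC[C@@]12C
F6 | step 11 | 3-O-tert-butyldimethylsilyl ether of 21 | COC(=O)C[C@H](C)CC[C@@H]1C(CO)=CC[C@@H]2C(C)(C)[C@H](O[Si](C)(C)C(C)(C)C)CC[C@@]12C
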